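1. Enabling feature: in the quinone ring (C1=O, C2–OMe, C3–OMe, C4=O, C5–chromanyl, C6–H) the two methoxy-bearing carbons C2 and C3 are each α to a carbonyl. Cutting C2–C3 therefore leaves two methoxymethyl ketones on the cis C5=C6 alkene, a (Z)-ene-1,4-dione, which is the oxidatively opened form of a 3-substituted 2,5-bis(methoxymethyl)furan.
2. Retrosynthetic cuts, in order: O–Si at the 7-OH; quinone C2–C3 (oxidative union of two enol carbons of like, nucleophilic polarity); the furan ring (singlet-oxygen opening read backwards); chroman O1–C8a (aryl C–O coupling); chroman C3–C4 (enolate benzylation); furan C3–CH2CO (boronate/bromoacetate coupling).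
3. Forward order: the furan ring is bought as 2,5-bis(hydroxymethyl)furan and the chroman arene as syringaldehyde. The two fragments are joined by alkylation, the pyran ring is closed next, and the furan is then opened and reclosed through its two side-chain CH2 carbons, so the quinone ring arises last; desilylation ends the route.
4. Stereochemistry: the only stereocentre, chroman C3 (S), is set by benzylation of the sodium enolate of an (S)-4-benzyl-2-oxazolidinone imide and is carried through unchanged.

Key step: step 13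

Remark: the terminal enol ether geometry of 20 and the configuration of the transient centres of 18 and 21 are left open, because none of them reaches the product; compounds 1, 6 and 9 are taken as commercial.

Step 1
Reactants: 1 2,5-bis(hydroxymethyl)furan
Product: 2 2,5-bis(methoxymethyl)furan
Conditions: NaH, MeI, THF, 0 °C to rt
Reagents that add atoms: iodomethane, CI
Why: Williamson ether synthesis on two primary furfuryl alkoxides, which installs at the outset the two methoxy groups that end up on quinone C2 and C3.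

Step 2
Reactants: 2 2,5-bis(methoxymethyl)furan
Product: 3 2-[2,5-bis(methoxymethyl)furan-3-yl]-4,4,5,5-tetramethyl-1,3,2-dioxaborolane
Conditions: B2pin2, [Ir(OMe)(cod)]2 (cat.), 4,4'-di-tert-butyl-2,2'-bipyridine, THF, 60 °C
Reagents that add atoms: bis(pinacolato)diboron, CC1(C)OB(OC1(C)C)B1OC(C)(C)C(C)(C)O1
Why: Iridium-catalysed aromatic C–H borylation; with both α-positions blocked, the two equivalent β-C–H bonds are the only ring sites, so a single monoboronate should form when 2 is kept in slight excess.

Step 3
Reactants: 3 2-[2,5-bis(methoxymethyl)furan-3-yl]-4,4,5,5-tetramethyl-1,3,2-dioxaborolane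
Product: 5 [2,5-bis(methoxymethyl)furan-3-yl]acetic acid, via ethyl ester 4 (not isolated)
Conditions: ethyl bromoacetate, Pd(OAc)2 (cat.), tri(1-naphthyl)phosphine, K3PO4, THF, H2O (2 equiv), rt; then LiOH, H2O, MeOH, rt; 1 M HCl to pH 3 at 0 °C
Reagents that add atoms: ethyl bromoacetate, CCOC(=O)CBr; lithium hydroxide, [Li+].[OH-]
Why: Suzuki–Miyaura-type coupling of an arylboron compound with an α-bromo ester (zerovalent palladium inserts into the C–Br bond and the palladium enolate is arylated by the boronate), followed by saponification in the same flask.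

Step 4
Reactants: 5 [2,5-bis(methoxymethyl)furan-3-yl]acetic acid; 6 (S)-4-benzyl-2-oxazolidinone
Product: 8 (4S)-4-benzyl-3-{[2,5-bis(methoxymethyl)furan-3-yl]acetyl}-1,3-oxazolidin-2-one, via mixed pivalic anhydride 7 (not isolated)
Conditions: PivCl, Et3N, THF, −20 °C; then 6, LiCl, −20 °C to rt
Reagents that add atoms: none
Why: N-Acylation of the Evans auxiliary through a mixed pivalic anhydride, in which the oxazolidinone (activated by LiCl/Et3N) attacks the unhindered arylacetyl carbonyl and not the pivaloyl one.

Step 5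
Reactants: 9 syringaldehyde (4-hydroxy-3,5-dimethoxybenzaldehyde)
Product: 10 2-bromo-4-hydroxy-3,5-dimethoxybenzaldehyde
Conditions: Br2, AcOH, rt
Reagents that add atoms: bromine, BrBr
Why: Electrophilic aromatic bromination; C2 and C6 are the only free ring positions, they are equivalent and each is ortho and para to a methoxy group, and the first bromine deactivates the ring against a second.

Step 6
Reactants: 10 2-bromo-4-hydroxy-3,5-dimethoxybenzaldehyde
Product: 11 2-bromo-3,5-dimethoxy-4-(triisopropylsilyloxy)benzaldehyde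
Conditions: TIPSCl, imidazole, DMF, rt
Reagents that add atoms: chlorotriisopropylsilane, CC(C)[Si](Cl)(C(C)C)C(C)C
Why: Silylation of the phenol; the triisopropylsilyl ether is chosen because it should survive amide base, hydride, Cs2CO3, singlet oxygen and Ag2O and can be removed at the end by fluoride without harm to a quinone.

Step 7
Reactants: 11 2-bromo-3,5-dimethoxy-4-(triisopropylsilyloxy)benzaldehyde
Product: 12 [2-bromo-3,5-dimethoxy-4-(triisopropylsilyloxy)phenyl]methanol
Conditions: NaBH4, MeOH, THF, 0 °C
Reagents that add atoms: none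
Why: Chemoselective borohydride reduction of the aldehyde to the benzylic alcohol; the aryl bromide and the silyl ether are inert.

Step 8
Reactants: 12 [2-bromo-3,5-dimethoxy-4-(triisopropylsilyloxy)phenyl]methanol
Product: 13 2-bromo-1-(bromomethyl)-3,5-dimethoxy-4-(triisopropylsilyloxy)benzene
Conditions: CBr4, PPh3, CH2Cl2, 0 °C
Reagents that add atoms: tetrabromomethane, BrC(Br)(Br)Br
Why: Appel reaction, which makes the benzylic bromide under neutral conditions so that neither the silyl ether nor the electron-rich benzylic position is exposed to acid.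

Step 9
Reactants: 8 (4S)-4-benzyl-3-{[2,5-bis(methoxymethyl)furan-3-yl]acetyl}-1,3-oxazolidin-2-one; 13 2-bromo-1-(bromomethyl)-3,5-dimethoxy-4-(triisopropylsilyloxy)benzene
Product: 15 (4S)-4-benzyl-3-{(2S)-2-[2,5-bis(methoxymethyl)furan-3-yl]-3-[2-bromo-3,5-dimethoxy-4-(triisopropylsilyloxy)phenyl]propanoyl}-1,3-oxazolidin-2-one, via sodium enolate 14 (not isolated)
Conditions: NaN(SiMe3)2, THF, −78 °C; then 13, −78 to −40 °C
Reagents that add atoms: none
Why: Evans asymmetric alkylation: the chelated sodium (Z)-enolate is shielded on one face by the C4 benzyl group of the auxiliary, so the benzylic bromide should add to the opposite face and set the (S) configuration of the future chroman C3.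

Step 10
Reactants: 15 (4S)-4-benzyl-3-{(2S)-2-[2,5-bis(methoxymethyl)furan-3-yl]-3-[2-bromo-3,5-dimethoxy-4-(triisopropylsilyloxy)phenyl]propanoyl}-1,3-oxazolidin-2-one
Product: 16 (2S)-2-[2,5-bis(methoxymethyl)furan-3-yl]-3-[2-bromo-3,5-dimethoxy-4-(triisopropylsilyloxy)phenyl]propan-1-ol
Conditions: LiBH4, MeOH (1 equiv), THF, 0 °C
Reagents that add atoms: none
Why: Reductive cleavage of the N-acyloxazolidinone to the primary alcohol with release of auxiliary 6; hydride attack at the exocyclic carbonyl is fast at 0 °C, so the α-stereocentre should not epimerize, and the aryl bromide is untouched.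

Step 11
Reactants: 16 (2S)-2-[2,5-bis(methoxymethyl)furan-3-yl]-3-[2-bromo-3,5-dimethoxy-4-(triisopropylsilyloxy)phenyl]propan-1-ol
Product: 17 (3S)-3-[2,5-bis(methoxymethyl)furan-3-yl]-6,8-dimethoxy-7-(triisopropylsilyloxy)chroman
Conditions: Pd(OAc)2 (cat.), 2-(di-tert-butylphosphino)-1,1'-binaphthyl, Cs2CO3, toluene, 70 °C
Reagents that add atoms: none
Why: Intramolecular Buchwald–Hartwig C–O coupling of the primary alcohol with the ortho aryl bromide, a known way to close the pyran ring of 3-arylchromans; the bulky electron-rich phosphine favours C–O reductive elimination over β-hydride elimination, and the stereocentre is not involved.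

Step 12
Reactants: 17 (3S)-3-[2,5-bis(methoxymethyl)furan-3-yl]-6,8-dimethoxy-7-(triisopropylsilyloxy)chroman
Product: 19 (3Z)-3-[(3S)-6,8-dimethoxy-7-(triisopropylsilyloxy)chroman-3-yl]-1,6-dimethoxyhex-3-ene-2,5-dione, via furan endoperoxide 18 (not isolated)
Conditions: O2, visible light, tetraphenylporphyrin (cat.), CH2Cl2, −78 °C; then Me2S, −78 °C to rt
Reagents that add atoms: dioxygen, O=O
Why: [4+2] cycloaddition of singlet oxygen across furan C2/C5 followed by reduction of the endoperoxide with Me2S, a standard furan-to-cis-enedione opening in which the Z geometry is inherited from the ring and the furan reacts far faster than the aryl ethers.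

Step 13
Reactants: 19 (3Z)-3-[(3S)-6,8-dimethoxy-7-(triisopropylsilyloxy)chroman-3-yl]-1,6-dimethoxyhex-3-ene-2,5-dione
Product: 23 5-[(3S)-6,8-dimethoxy-7-(triisopropylsilyloxy)chroman-3-yl]-2,3-dimethoxy-1,4-benzoquinone, via bis(silyl enol ether) 20 (not isolated), via cyclohexenedione 21 (not isolated), via hydroquinone 22 (not isolated)
Conditions: Et3N, TMSOTf, CH2Cl2, −78 to 0 °C; solvent switch; Ag2O, DMSO, rt
Reagents that add atoms: none
Why: Proposed new method: soft enolization of both methoxymethyl ketones gives the (3Z)-1,6-dimethoxy-2,5-bis(silyloxy)hexatriene 20, in which the Z alkene inherited from the furan holds the two enol termini (the future quinone C2 and C3) next to each other; Ag2O then converts one silyl enol ether into a silver enolate that fragments to an α-keto radical, this radical adds to the terminus of the second enol ether, and a second one-electron oxidation with loss of both silyl groups gives diketone 21, which enolizes twice to the aromatic hydroquinone 22 that Ag2O oxidizes to quinone 23. The closest known reaction types are the oxidative coupling of silyl enol ethers to 1,4-diketones with Ag2O in DMSO and the intramolecular oxidative coupling of ketone bis-enolates to cyclic 1,4-diketones, and the argument for the extension is that the tetraoxygenated triene is far more easily oxidized than a simple enol ether and that the product is driven forward by aromatization. The six-membered carbocycle closes by a 6-endo-trig radical addition (formally the recombination of the two α-keto radical termini of a cis-enedione), whereas the competing aldol of one enol carbon onto the distal carbonyl would be a disfavoured 5-(enolendo)-exo-trig closure. No new stereocentre survives, since the two sp3 centres of 21 become sp2, and the chroman C3 centre is left alone because enolization goes to the more acidic, unhindered CH2OMe groups and not to the γ-methine. The step needs chemoselectivity for the enol ethers over the tetraoxygenated chroman arene and its silyl ether, which the mild, non-acidic oxidant Ag2O secures, and ring closure over intermolecular coupling, which the Z geometry and dilution secure. It also needs tautomerization of 21 to outrun β-elimination of methanol, which should hold because both remaining ring C–H bonds are α to a carbonyl and their loss gives an arene.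

Step 14
Reactants: 23 5-[(3S)-6,8-dimethoxy-7-(triisopropylsilyloxy)chroman-3-yl]-2,3-dimethoxy-1,4-benzoquinone
Product: 24 5-[(3S)-7-hydroxy-6,8-dimethoxychroman-3-yl]-2,3-dimethoxy-1,4-benzoquinone
Conditions: HF·pyridine, THF, 0 °C to rt
Reagents that add atoms: none
Why: Fluoride-induced cleavage of the aryl triisopropylsilyl ether, which should leave the methoxyquinone, the aryl methyl ethers and the stereocentre untouched and give the target.

Compound list
1 | 2,5-bis(hydroxymethyl)furan | OCc1ccc(CO)o1 | starting material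
2 | 2,5-bis(methoxymethyl)furan | COCc1ccc(COC)o1 | intermediate
3 | 2-[2,5-bis(methoxymethyl)furan-3-yl]-4,4,5,5-tetramethyl-1,3,2-dioxaborolane | COCc1oc(COC)cc1B2OC(C)(C)C(C)(C)O2 | intermediate
4 | ethyl [2,5-bis(methoxymethyl)furan-3-yl]acetate | CCOC(=O)Cc1cc(COC)oc1COC | intermediate
5 | [2,5-bis(methoxymethyl)furan-3-yl]acetic acid | OC(=O)Cc1cc(COC)oc1COC | intermediate
6 | (S)-4-benzyl-2-oxazolidinone | O=C1N[C@@H](Cc2ccccc2)CO1 | starting material
7 | [2,5-bis(methoxymethyl)furan-3-yl]acetic pivalic anhydride | CC(C)(C)C(=O)OC(=O)Cc1cc(COC)oc1COC | intermediate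
8 | (4S)-4-benzyl-3-{[2,5-bis(methoxymethyl)furan-3-yl]acetyl}-1,3-oxazolidin-2-one | COCc1oc(COC)cc1CC(=O)N1[C@@H](Cc2ccccc2)COC1=O | intermediate
9 | syringaldehyde (4-hydroxy-3,5-dimethoxybenzaldehyde) | COc1cc(C=O)cc(OC)c1O | starting material
10 | 2-bromo-4-hydroxy-3,5-dimethoxybenzaldehyde | COc1cc(C=O)c(Br)c(OC)c1O | intermediate
11 | 2-bromo-3,5-dimethoxy-4-(triisopropylsilyloxy)benzaldehyde | COc1cc(C=O)c(Br)c(OC)c1O[Si](C(C)C)(C(C)C)C(C)C | intermediate
12 | [2-bromo-3,5-dimethoxy-4-(triisopropylsilyloxy)phenyl]methanol | COc1cc(CO)c(Br)c(OC)c1O[Si](C(C)C)(C(C)C)C(C)C | intermediate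
13 | 2-bromo-1-(bromomethyl)-3,5-dimethoxy-4-(triisopropylsilyloxy)benzene | COc1cc(CBr)c(Br)c(OC)c1O[Si](C(C)C)(C(C)C)C(C)C | intermediate
14 | sodium (Z)-enolate of imide 8 | [Na+].[O-]/C(=C\c1cc(COC)oc1COC)N1[C@@H](Cc2ccccc2)COC1=O | intermediate
15 | (4S)-4-benzyl-3-{(2S)-2-[2,5-bis(methoxymethyl)furan-3-yl]-3-[2-bromo-3,5-dimethoxy-4-(triisopropylsilyloxy)phenyl]propanoyl}-1,3-oxazolidin-2-one | COCc1oc(COC)cc1[C@H](Cc2cc(OC)c(O[Si](C(C)C)(C(C)C)C(C)C)c(OC)c2Br)C(=O)N3[C@@H](Cc4ccccc4)COC3=O | intermediate
16 | (2S)-2-[2,5-bis(methoxymethyl)furan-3-yl]-3-[2-bromo-3,5-dimethoxy-4-(triisopropylsilyloxy)phenyl]propan-1-ol | COCc1oc(COC)cc1[C@H](Cc2cc(OC)c(O[Si](C(C)C)(C(C)C)C(C)C)c(OC)c2Br)CO | intermediate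
17 | (3S)-3-[2,5-bis(methoxymethyl)furan-3-yl]-6,8-dimethoxy-7-(triisopropylsilyloxy)chroman | COCc1oc(COC)cc1[C@H]2COc3c(cc(OC)c(O[Si](C(C)C)(C(C)C)C(C)C)c3OC)C2 | intermediate
18 | furan endoperoxide: 5-[(3S)-6,8-dimethoxy-7-(triisopropylsilyloxy)chroman-3-yl]-1,4-bis(methoxymethyl)-2,3,7-trioxabicyclo[2.2.1]hept-5-ene (both bridgehead epimers) | COCC12OOC(COC)(O1)C=C2[C@H]3COc4c(cc(OC)c(O[Si](C(C)C)(C(C)C)C(C)C)c4OC)C3 | intermediate
19 | (3Z)-3-[(3S)-6,8-dimethoxy-7-(triisopropylsilyloxy)chroman-3-yl]-1,6-dimethoxyhex-3-ene-2,5-dione | COCC(=O)/C(=C\C(=O)COC)[C@H]1COc2c(cc(OC)c(O[Si](C(C)C)(C(C)C)C(C)C)c2OC)C1 | intermediate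
20 | (3Z)-3-[(3S)-6,8-dimethoxy-7-(triisopropylsilyloxy)chroman-3-yl]-1,6-dimethoxy-2,5-bis(trimethylsilyloxy)hexa-1,3,5-triene | COC=C(O[Si](C)(C)C)/C(=C\C(O[Si](C)(C)C)=COC)[C@H]1COc2c(cc(OC)c(O[Si](C(C)C)(C(C)C)C(C)C)c2OC)C1 | intermediate
21 | 2-[(3S)-6,8-dimethoxy-7-(triisopropylsilyloxy)chroman-3-yl]-5,6-dimethoxycyclohex-2-ene-1,4-dione (mixture at C5 and C6) | COC1C(OC)C(=O)C([C@H]2COc3c(cc(OC)c(O[Si](C(C)C)(C(C)C)C(C)C)c3OC)C2)=CC1=O | intermediate
22 | 5-[(3S)-6,8-dimethoxy-7-(triisopropylsilyloxy)chroman-3-yl]-2,3-dimethoxybenzene-1,4-diol | COc1c(OC)c(O)c([C@H]2COc3c(cc(OC)c(O[Si](C(C)C)(C(C)C)C(C)C)c3OC)C2)cc1O | intermediate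
23 | 5-[(3S)-6,8-dimethoxy-7-(triisopropylsilyloxy)chroman-3-yl]-2,3-dimethoxy-1,4-benzoquinone | COC1=C(OC)C(=O)C([C@H]2COc3c(cc(OC)c(O[Si](C(C)C)(C(C)C)C(C)C)c3OC)C2)=CC1=O | intermediate
24 | 5-[(3S)-7-hydroxy-6,8-dimethoxychroman-3-yl]-2,3-dimethoxy-1,4-benzoquinone | COC1=C(OC)C(=O)C([C@H]2COc3c(cc(OC)c(O)c3OC)C2)=CC1=O | target

Total step count: 14. Longest linear sequence: 10 steps (steps 1–4 and 9–14; the syringaldehyde branch, steps 5–8 and 9–14, is equally long).

Steps most likely to fail

1. Step 13 (proposed new method). What may go wrong: β-elimination of methanol from the ring-closed diketone before it aromatizes, hydrolysis of the silyl enol ethers or intermolecular coupling before ring closure, and amine-induced Z-to-E isomerization of the enedione before silylation. The fallback uses known reaction types, sets out from 19 and comes back at 23. Compound 20 is made as in step 13 and heated without oxidant (toluene, 90 °C), where a (3Z)-hexatriene should close by thermal disrotatory 6π-electrocyclization to 2-[(3S)-6,8-dimethoxy-7-(triisopropylsilyloxy)chroman-3-yl]-5,6-dimethoxy-1,4-bis(trimethylsilyloxy)cyclohexa-1,3-diene F1. Dehydrogenation with DDQ (benzene, rt) should give 5-[(3S)-6,8-dimethoxy-7-(triisopropylsilyloxy)chroman-3-yl]-2,3-dimethoxy-1,4-bis(trimethylsilyloxy)benzene F2. Methanolysis of the two aryl trimethylsilyl ethers (MeOH, citric acid, 0 °C) gives hydroquinone 22, which Ag2O (Et2O, rt) oxidizes to 23. No β-methoxy ketone is formed in this sequence.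

2. Step 11. What may go wrong: slow C–O reductive elimination at the di-ortho-substituted, electron-rich aryl group, so that β-hydride elimination of the palladium alkoxide reduces the arene and oxidizes the alcohol. The fallback sets out from 16 and comes back at 17. Miyaura borylation (B2pin2, PdCl2(dppf), KOAc, dioxane, 80 °C) should give (2S)-2-[2,5-bis(methoxymethyl)furan-3-yl]-3-[3,5-dimethoxy-2-(4,4,5,5-tetramethyl-1,3,2-dioxaborolan-2-yl)-4-(triisopropylsilyloxy)phenyl]propan-1-ol F3. Oxidation (NaBO3·4H2O, THF/H2O, rt) gives 6-{(2S)-2-[2,5-bis(methoxymethyl)furan-3-yl]-3-hydroxypropyl}-2,4-dimethoxy-3-(triisopropylsilyloxy)phenol F4. Mitsunobu ring closure (PPh3, DIAD, THF, 0 °C), an SN2 displacement at the primary carbon that does not touch the stereocentre, then gives 17.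

3. Step 3. What may go wrong: protodeboronation of the electron-rich furylboronate under the basic aqueous conditions, or slow transmetalation of the hindered pinacol ester. The fallback reverses the roles of the partners, sets out from 3 and comes back at 4, which is saponified to 5 as in step 3. Bromodeboronation (CuBr2, MeOH/H2O, 60 °C) should give 3-bromo-2,5-bis(methoxymethyl)furan F5, and palladium-catalysed arylation of the Reformatsky reagent (BrZnCH2CO2Et, Pd(dba)2, P(t-Bu)3, THF, rt) then gives ester 4.

Further compounds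
F1 | step 13 | 2-[(3S)-6,8-dimethoxy-7-(triisopropylsilyloxy)chroman-3-yl]-5,6-dimethoxy-1,4-bis(trimethylsilyloxy)cyclohexa-1,3-diene | COC1C(OC)C(O[Si](C)(C)C)=C([C@H]2COc3c(cc(OC)c(O[Si](C(C)C)(C(C)C)C(C)C)c3OC)C2)C=C1O[Si](C)(C)C
F2 | step 13 | 5-[(3S)-6,8-dimethoxy-7-(triisopropylsilyloxy)chroman-3-yl]-2,3-dimethoxy-1,4-bis(trimethylsilyloxy)benzene | COc1c(OC)c(O[Si](C)(C)C)c([C@H]2COc3c(cc(OC)c(O[Si](C(C)C)(C(C)C)C(C)C)c3OC)C2)cc1O[Si](C)(C)C
F3 | step 11 | (2S)-2-[2,5-bis(methoxymethyl)furan-3-yl]-3-[3,5-dimethoxy-2-(4,4,5,5-tetramethyl-1,3,2-dioxaborolan-2-yl)-4-(triisopropylsilyloxy)phenyl]propan-1-ol | COCc1oc(COC)cc1[C@H](Cc2cc(OC)c(O[Si](C(C)C)(C(C)C)C(C)C)c(OC)c2B3OC(C)(C)C(C)(C)O3)CO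
F4 | step 11 | 6-{(2S)-2-[2,5-bis(methoxymethyl)furan-3-yl]-3-hydroxypropyl}-2,4-dimethoxy-3-(triisopropylsilyloxy)phenol | COCc1oc(COC)cc1[C@H](Cc2cc(OC)c(O[Si](C(C)C)(C(C)C)C(C)C)c(OC)c2O)CO
F5 | step 3 | 3-bromo-2,5-bis(methoxymethyl)furan | COCc1oc(COC)cc1Br
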